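I kept the accounts in millimolar of reagent, since the volume stays constant and every unit of reagent must land in some entry.

    reagent + catalyst + left-handed substrate → catalyst + left-handed product (k1 = 5.38 × 10⁵ M⁻² h⁻¹)
    reagent + catalyst + right-handed substrate → catalyst + right-handed product (k2 = 5670 M⁻² h⁻¹)
    precatalyst → catalyst (k3 = 0.0696 h⁻¹)
    reagent → decomposition product (k4 = 4.44 × 10⁻⁴ h⁻¹)

left-handed substrate 20 mM; reagent 1.10 equiv; precatalyst 0.2 mol%; right-handed substrate 20 mM

* the form that holds most of the catalyst when 50% of the left-handed substrate and right-handed substrate together are converted (precatalyst / catalyst)
* its share of the catalyst then
* factor on the rate of making left-handed product when 50% of the left-handed substrate and right-handed substrate together are converted if reagent is charged twice over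
* factor on the rate when 50% of the left-handed substrate and right-handed substrate together are converted if precatalyst is charged at 1 mol% instead

Reagent is the limiting reagent, because c(reagent) stands lower than the two substrates together. I closed the books at the moment asked about:

charged: 22.0 mM
into the two products: 20.0 mM
surplus before decomposition: 2.00 mM
into decomposition product, at the opening pace: 0.00977 mM h⁻¹

The second entry holds whatever the split between the substrates, because each turnover takes one reagent.

Control changes hands where c(left-handed substrate) falls to the surplus. Before that crossing, reagent falls along with it. After it, c(reagent) lingers near the surplus and left-handed substrate decays pseudo-first-order. With all 0.0400 mM of catalyst working, the time constant of that tail is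

tail = one over (constant of the left-handed step × c(catalyst) × surplus) = 23.2 h

Over one tail, decomposition at the opening pace takes 0.227 mM, less than the surplus.

The quantity I carried is the activation time, the mean wait of a precatalyst before it becomes catalyst, which is the inverse of its rate constant:

activation time = 14.4 h
share of precatalyst = exp(−t / activation time)

The tail is longer than the activation time, so for the moment one tail after the start I reckoned precatalyst at 20.0%, and I committed to catalyst as the main form.

Reagent and catalyst cancel in the ratio of the two steps, so c(left-handed substrate) at this conversion is the same in each variant. Each factor is therefore a reagent ratio times a catalyst ratio. Counted before decomposition, doubled reagent gives 12.0 on reagent, and counted as fully activated, 1 mol% precatalyst gives 5.00 on catalyst. I expected both to shrink through unfinished activation, and my reckoning stopped there.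

The forecast gave catalyst at 96.7% with factors 8.5 and 3.7, noting that “Reagent is then nearly exhausted”.

The flask gave catalyst at 96.7%, with factors 8.47 and 3.72.

In the first flask the conversion was reached at 49.0 h, later than the activation time by a factor of 3.40, and the exponential turns that into 3.33% precatalyst, beside the 3.31% that stood there. In the flask with 1 mol% precatalyst, 31.2% remained at that conversion, which the same activation time reads as 16.8 h, and the loading times the ratio of the activated shares gives 3.56, beside the factor 3.72 of that flask.

Its constants were set for the occasion; the result is computed.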